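0.119 mole of left-handed product per mole of partner charged: that is what the dusk run holds on its plateau, and this partner yield, the plateau c(left-handed product) divided by the charged c(partner), is the number to carry to the flask.

the same everywhere: precatalyst 0.50 mM

|  | left-handed substrate | right-handed substrate | partner | remark | time |
|---|---|---|---|---|---|
| autumn | 0.50 M | 0.50 M | 0.75 M | run made earlier |  |
| dawn | 0.50 M | 0.50 M | 3 M | run made earlier |  |
| dusk | 0.25 M | 0.25 M | 1.5 M | run made earlier |  |
| flask | 0.50 M | 0.50 M | 1.50 M |  | 1.5 h |

- autumn (time / min: left-handed product / %): 8.00: 3; 20.0: 6; 40.0: 6; 60.0: 7; 80.0: 8; 120: 5
- dawn (time / min: left-handed product / %): 8.00: 24; 20.0: 43; 40.0: 44; 60.0: 49; 80.0: 47; 120: 48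
- dusk (time / min: left-handed product / %): 8.00: 9; 15.0: 26; 30.0: 35; 60.0: 35; 120: 37

(standard deviation of a reading: 2 percentage points)

- free catalyst is single-handed; left-handed substrate and right-handed substrate are mirror images of each other, charged as a racemate, each of them at the stated concentration
- the reaction counts as stopped when no species that holds the left-handed substrate and right-handed substrate together changes by six tenths of a point or more over the second half of the time

- the state of affairs at 1.5 h: stopped, and by what, or still going (the partner has run out first / no working catalyst is left / all of the left-handed substrate has reacted / forward and back rates have come level / it is still moving)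
- amount of left-handed product at 1.5 h, in percent of the left-handed substrate and right-handed substrate together charged

The dusk run in slow motion: by 8.00 min the left-handed product has crept to 9%. The middle stretch is the fast one, with 26% at 15.0 min. At 30.0 min it reads 35% and at 120 min 37%, flat within the scatter of 2 percentage points. The dusk plateau, 0.178 M, leaves 0.0717 M of left-handed substrate unreacted, so a shortage of that substrate does not end dusk.

The same count gives 0.0867 in the autumn run, from 0.75 M of partner, and 0.157 in the dawn run, from 3 M. Both hold the flask's substrate charge, and the flask's 1.50 M is their geometric mean, so interpolation gives 0.117. Dusk, with half that substrate but the flask's partner, reads 0.119. This reckoning therefore commits the flask to 17.8% of left-handed product, flat well before 1.5 h, and names the partner as the stop.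

The forecast says no working catalyst is left and 30%, holding that “the catalyst most likely forms slowly (dusk shows an induction period) and then dies”. It parts from the reckoning here on the stop and by 12 points.

The flask gives: the partner has run out first, with 18.3% of left-handed product.

    free catalyst + right-handed substrate ⇌ catalyst intermediate B (K = 11.0 M⁻¹, k = 8690 M⁻¹ min⁻¹)
    partner → decomposed reagent (k = 0.0666 min⁻¹)
    free catalyst + left-handed substrate ⇌ catalyst intermediate A (K = 1.13 M⁻¹, k = 4990 M⁻¹ min⁻¹)
    partner + catalyst intermediate B → free catalyst + right-handed product (k = 174 M⁻¹ min⁻¹)
    partner + precatalyst → free catalyst + spent reagent (k = 0.106 M⁻¹ min⁻¹)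
    partner + catalyst intermediate A → free catalyst + left-handed product (k = 513 M⁻¹ min⁻¹)

Charged at 1.50 M, the partner stands at 0% at 1.50 h, with 0.936 M turned to decomposed reagent and left-handed substrate still at 31.7% of both substrates charged. The partner yield of the flask is 0.122, against the 0.119 carried from dusk. Without the decay of partner the same flask reaches 50.0% of left-handed product. A neighbour flask charged with 0.0013 M of precatalyst also ends with partner at 0%, but with decomposed reagent at 0.692 M and a partner yield of 0.217.

The runs stem from a simulated flask for an exercise, noise included.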